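**Plan**
- Cuts: the four O–Me caps come off first. C2'–Br and C3'–Br go back to C–H, and both outer rings go back to 4-aryloxy-2-bromocyclohexenones. C4'–C5' and C5'–C6' are then cut in each ring, which excises C5'(Br) as CBr2. The two C1'–O bonds are cut last.
- Enabling feature: in each outer ring C5' carries Br and sits between the hydroxyl carbon C4' and C6'–H. CBr2 insertion between a ketone carbon and its α-CH places a C–Br at exactly this position.
- Forward: the central ring comes from bromanil, and two cyclopentenone rings are attached through oxygen by addition–elimination. 1,4-Hydrosilylation fixes both enol ethers, and both five-membered rings are expanded to six-membered rings in one operation. Aromatisation, bromination and demethylation follow.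
- Conjugate addition of this hindered, acidic hydroquinone to cyclopentenone would be reversible, so hydride rather than aryloxide is the group added in 1,4-fashion.
- Stereochemistry: the target has none. The two C1' centres of the alicyclic intermediates form without control, are spectators and vanish on aromatisation.

Key step: step 6

Remark (locants): outer-ring atoms carry the target locants throughout.
- C1' is the ether carbon.
- C2' and C3' are the two CH2 groups (later C–Br).
- C4' is the carbonyl, enol or phenol carbon.
- C5' is the inserted carbon.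
- C6' is the CH next to C1'.

Remark (assumption): intermediates with two C1' centres are carried on as meso/dl mixtures. Names and SMILES show the meso (R,S) form.

**Step 1**
Reactants: 1 bromanil (2,3,5,6-tetrabromo-1,4-benzoquinone)
Product: 2 2,5-dibromo-3,6-dimethoxy-1,4-benzoquinone
Conditions: NaOMe (2.05 equiv), MeOH, 0 °C to rt
Reagents that add atoms: sodium methoxide, C[O-].[Na+]
Why: Twofold addition–elimination of methoxide on the haloquinone; the first methoxy group deactivates its own vinylogous-ester half, so the second should enter at the para-related carbon, the usual 2,5-pattern of haloanil alkoxylation.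

**Step 2**
Reactants: 2 2,5-dibromo-3,6-dimethoxy-1,4-benzoquinone
Product: 3 2,5-dibromo-3,6-dimethoxybenzene-1,4-diol
Conditions: Na2S2O4, EtOAc–H2O, rt, Ar
Reagents that add atoms: none
Why: Dithionite reduction of a quinone to its hydroquinone, which leaves C–Br and O–Me bonds untouched.

**Step 3**
Reactants: 4 cyclopentane-1,3-dione
Product: 5 3-chlorocyclopent-2-en-1-one
Conditions: (COCl)2 (1.1 equiv), DMF (cat.), CH2Cl2, 0 °C to rt
Reagents that add atoms: oxalyl chloride, O=C(Cl)C(=O)Cl
Why: Activation of the enol oxygen of a cyclic 1,3-diketone and its displacement by chloride, the standard preparation of β-chloro enones.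

**Step 4**
Reactants: 3 2,5-dibromo-3,6-dimethoxybenzene-1,4-diol; 5 3-chlorocyclopent-2-en-1-one (2.2 equiv)
Product: 6 3,3'-[(2,5-dibromo-3,6-dimethoxy-1,4-phenylene)bis(oxy)]bis(cyclopent-2-en-1-one)
Conditions: Cs2CO3 (2.2 equiv), degassed MeCN, rt to 50 °C, Ar
Reagents that add atoms: none
Why: Vinylic addition–elimination of an aryloxide at the β-carbon of a β-chloro enone, the usual route to 3-aryloxy enones, should form both C1'–O bonds irreversibly; the fully substituted ring excludes C-alkylation.

**Step 5**
Reactants: 6 3,3'-[(2,5-dibromo-3,6-dimethoxy-1,4-phenylene)bis(oxy)]bis(cyclopent-2-en-1-one)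
Product: 7 1,4-dibromo-2,5-dimethoxy-3,6-bis{[3-(triethylsilyloxy)cyclopent-2-en-1-yl]oxy}benzene (meso/dl mixture)
Conditions: Et3SiH (3 equiv), RhCl(PPh3)3 (3 mol %), toluene, 50 °C; filtration through basic alumina
Reagents that add atoms: triethylsilane, CC[SiH](CC)CC
Why: Proposed new method: oxidative addition of Et3Si–H to monovalent rhodium, silyl transfer to the carbonyl oxygen and C–H reductive elimination at the β-carbon of the resulting 1-silyloxy-3-aryloxyallyl rhodium hydride should place hydrogen on C1' and silicon on oxygen without freeing an enolate that could expel the aryloxide, so the double bond is locked between C4' and C6'; the closest known reaction types are the RhCl(PPh3)3-catalysed 1,4-hydrosilylation of simple cyclic enones with monohydrosilanes and the conjugate reduction of chromones and dihydropyranones, whereas an isolable silyl enol ether from an exocyclic β-aryloxy enone is not documented; the two C1' centres form without mutual control, which does not matter.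

**Step 6**
Reactants: 7 1,4-dibromo-2,5-dimethoxy-3,6-bis{[3-(triethylsilyloxy)cyclopent-2-en-1-yl]oxy}benzene; 8 bromoform
Product: 10 4,4'-[(2,5-dibromo-3,6-dimethoxy-1,4-phenylene)bis(oxy)]bis(2-bromocyclohex-2-en-1-one) (meso/dl mixture), via bis(dibromocyclopropane) adduct 9 (not isolated)
Conditions: CHBr3 (5 equiv), KOtBu (5 equiv, in portions), pentane–toluene, −30 to 0 °C; filtration, then toluene, 60 °C
Reagents that add atoms: bromoform 8, BrC(Br)Br
Why: Bromoform and KOtBu release dibromocarbene by α-elimination, and it adds in a concerted (2+1) cheletropic step to the C4'=C6' enol-ether double bond of each five-membered ring, from the face away from the aryloxy group, to give the bis(6,6-dibromobicyclo[3.1.0]hexane) 9. In each adduct the endo bromide (the one lying over the five-membered ring) leaves in concert with disrotatory two-electron electrocyclic opening of the shared C4'–C6' bond, the silyloxy group stabilises the cyclohexenyl cation, and bromide strips silicon to unveil the 2-bromocyclohex-2-enone. Mode of closure: each three-membered ring is closed by the cycloaddition, which makes C4'–C5' and C5'–C6' (C5'–Br comes with the carbene), and each six-membered ring then arises by cleavage of the zero-atom bridge, that is by ring expansion and not by cyclisation. The closest known reaction type is exactly this dihalocarbene addition to cyclic silyl enol ethers with rearrangement to 2-halocycloalk-2-enones, here run twice in one molecule. No lasting stereocentre is created: the cyclopropane centres of 9 are set by anti approach and disappear on opening, and the C1' centres are spectators. The step needs site selectivity (secured because the enol ethers are the only nucleophilic alkenes and the hexasubstituted central ring offers no position) and positional selectivity for insertion between C4' and C6' (secured by the location of the double bond fixed in step 5); adding the base in portions at low temperature keeps the allylic aryl ether and the nascent enone away from excess alkoxide.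

**Step 7**
Reactants: 10 4,4'-[(2,5-dibromo-3,6-dimethoxy-1,4-phenylene)bis(oxy)]bis(2-bromocyclohex-2-en-1-one)
Product: 13 4,4'-[(2,5-dibromo-3,6-dimethoxy-1,4-phenylene)bis(oxy)]bis(2,6-dibromophenol), via bis(2,6-dibromo enone) 11 (not isolated), via bis(3-bromo-4-hydroxyphenyl) ether 12 (not isolated)
Conditions: Br2 (4.1 equiv), anhydrous AcOH, rt to 60 °C
Reagents that add atoms: bromine, BrBr
Why: Acid-catalysed bromination at C3' and loss of HBr give a 4H-cyclohexa-2,5-dienone that tautomerises at once to the phenol (classical bromination–dehydrobromination aromatisation of cyclohexenones), and the phenol then takes one more bromine at its only free ortho position C3', while C2' and C6', meta to the hydroxyl, should resist uncatalysed bromine; the C1' stereocentres are erased here.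

**Step 8**
Reactants: 13 4,4'-[(2,5-dibromo-3,6-dimethoxy-1,4-phenylene)bis(oxy)]bis(2,6-dibromophenol)
Product: 14 1,4-dibromo-2,5-bis(3,5-dibromo-4-methoxyphenoxy)-3,6-dimethoxybenzene
Conditions: MeI (3 equiv), K2CO3 (2.5 equiv), DMF, rt
Reagents that add atoms: iodomethane, CI
Why: Williamson O-methylation of the acidic 2,6-dibromophenols; capping the para-aryloxyphenols blocks their oxidation to quinones during the forcing bromination that follows, and the caps leave later together with the central methyl ethers.

**Step 9**
Reactants: 14 1,4-dibromo-2,5-bis(3,5-dibromo-4-methoxyphenoxy)-3,6-dimethoxybenzene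
Product: 15 1,4-dibromo-2,5-dimethoxy-3,6-bis(2,3,5-tribromo-4-methoxyphenoxy)benzene
Conditions: Br2 (2.3 equiv), FeBr3 (10 mol %), 1,2-dichloroethane, 40 °C
Reagents that add atoms: bromine, BrBr
Why: Lewis-acid-catalysed electrophilic aromatic bromination ortho to the diaryl-ether oxygen, as practised on methoxylated polybromodiphenyl ethers; C2' and C6' are equivalent in 14 so a single isomer should result, and the new bromine, meta to the last C–H, deactivates that ring strongly against a second entry.

**Step 10**
Reactants: 15 1,4-dibromo-2,5-dimethoxy-3,6-bis(2,3,5-tribromo-4-methoxyphenoxy)benzene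
Product: 17 2,5-dibromo-3,6-bis(2,3,5-tribromo-4-hydroxyphenoxy)benzene-1,4-diol (CNP0163357.0), via tetrakis(dibromoboryl) ether 16 (not isolated)
Conditions: BBr3 (8 equiv), CH2Cl2, −78 °C to rt; degassed H2O
Reagents that add atoms: none
Why: BBr3 cleavage of aryl methyl ethers through aryloxyboranes that hydrolyse on work-up; diaryl-ether and C–Br bonds are inert to the reagent.

**Compound list**
1 | bromanil | BrC1=C(Br)C(=O)C(Br)=C(Br)C1=O | starting material
2 | 2,5-dibromo-3,6-dimethoxy-1,4-benzoquinone | COC1=C(Br)C(=O)C(OC)=C(Br)C1=O | intermediate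
3 | 2,5-dibromo-3,6-dimethoxybenzene-1,4-diol | COc1c(Br)c(O)c(OC)c(Br)c1O | intermediate
4 | cyclopentane-1,3-dione | O=C1CCC(=O)C1 | starting material
5 | 3-chlorocyclopent-2-en-1-one | O=C1CCC(Cl)=C1 | intermediate
6 | 3,3'-[(2,5-dibromo-3,6-dimethoxy-1,4-phenylene)bis(oxy)]bis(cyclopent-2-en-1-one) | COc1c(Br)c(OC2=CC(=O)CC2)c(OC)c(Br)c1OC1=CC(=O)CC1 | intermediate
7 | 1,4-dibromo-2,5-dimethoxy-3,6-bis{[3-(triethylsilyloxy)cyclopent-2-en-1-yl]oxy}benzene (meso form drawn) | COc1c(Br)c(O[C@H]2CCC(O[Si](CC)(CC)CC)=C2)c(OC)c(Br)c1O[C@@H]1CCC(O[Si](CC)(CC)CC)=C1 | intermediate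
8 | bromoform | BrC(Br)Br | starting material
9 | 1,4-dibromo-2,5-dimethoxy-3,6-bis{[6,6-dibromo-5-(triethylsilyloxy)bicyclo[3.1.0]hexan-2-yl]oxy}benzene (CBr2 anti to the aryloxy group, meso form drawn) | COc1c(Br)c(O[C@H]2CC[C@@]3(O[Si](CC)(CC)CC)[C@@H]2C3(Br)Br)c(OC)c(Br)c1O[C@@H]1CC[C@]2(O[Si](CC)(CC)CC)[C@H]1C2(Br)Br | intermediate
10 | 4,4'-[(2,5-dibromo-3,6-dimethoxy-1,4-phenylene)bis(oxy)]bis(2-bromocyclohex-2-en-1-one) (meso form drawn) | COc1c(Br)c(O[C@H]2CCC(=O)C(Br)=C2)c(OC)c(Br)c1O[C@@H]1CCC(=O)C(Br)=C1 | intermediate
11 | 4,4'-[(2,5-dibromo-3,6-dimethoxy-1,4-phenylene)bis(oxy)]bis(2,6-dibromocyclohex-2-en-1-one) (epimers at CHBr) | COc1c(Br)c(O[C@H]2CC(Br)C(=O)C(Br)=C2)c(OC)c(Br)c1O[C@@H]1CC(Br)C(=O)C(Br)=C1 | intermediate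
12 | 4,4'-[(2,5-dibromo-3,6-dimethoxy-1,4-phenylene)bis(oxy)]bis(2-bromophenol) | COc1c(Br)c(Oc2ccc(O)c(Br)c2)c(OC)c(Br)c1Oc1ccc(O)c(Br)c1 | intermediate
13 | 4,4'-[(2,5-dibromo-3,6-dimethoxy-1,4-phenylene)bis(oxy)]bis(2,6-dibromophenol) | COc1c(Br)c(Oc2cc(Br)c(O)c(Br)c2)c(OC)c(Br)c1Oc1cc(Br)c(O)c(Br)c1 | intermediate
14 | 1,4-dibromo-2,5-bis(3,5-dibromo-4-methoxyphenoxy)-3,6-dimethoxybenzene | COc1c(Br)cc(Oc2c(OC)c(Br)c(Oc3cc(Br)c(OC)c(Br)c3)c(OC)c2Br)cc1Br | intermediate
15 | 1,4-dibromo-2,5-dimethoxy-3,6-bis(2,3,5-tribromo-4-methoxyphenoxy)benzene | COc1c(Br)cc(Oc2c(OC)c(Br)c(Oc3cc(Br)c(OC)c(Br)c3Br)c(OC)c2Br)c(Br)c1Br | intermediate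
16 | tetrakis(O-dibromoboryl) derivative of the target | BrB(Br)Oc1c(Br)cc(Oc2c(OB(Br)Br)c(Br)c(Oc3cc(Br)c(OB(Br)Br)c(Br)c3Br)c(OB(Br)Br)c2Br)c(Br)c1Br | intermediate
17 | 2,5-dibromo-3,6-bis(2,3,5-tribromo-4-hydroxyphenoxy)benzene-1,4-diol (CNP0163357.0) | Oc1c(Br)cc(Oc2c(O)c(Br)c(Oc3cc(Br)c(O)c(Br)c3Br)c(O)c2Br)c(Br)c1Br | target

Total step count: 10. Longest linear sequence: 9 (steps 1, 2 and 4–10, from bromanil).

**Steps most likely to fail**

**Step 5.**
- What may go wrong: hydride may be delivered to the carbonyl carbon instead of the β-carbon. Turnover may be sluggish on the electron-rich vinylogous ester. Rhodium may also ionise the new allylic C–O bond, with reductive loss of the aryloxy group.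
- Fallback: this sets out from 3, with the C5 partner drawn from 4, and comes back at 10. The enol ether is made before the C1'–O bond, which is then formed by SN2 displacement at an sp3 carbon.
- Dione 4 is O-silylated (iPr3SiOTf, Et3N, CH2Cl2) to 3-(triisopropylsilyloxy)cyclopent-2-en-1-one F1.
- 1,2-Reduction (iBu2AlH, toluene, −78 °C, basic work-up) gives racemic 3-(triisopropylsilyloxy)cyclopent-2-en-1-ol F2.
- A twofold Mitsunobu reaction of 3 with F2 (PPh3, DIAD, THF, 0 °C) gives the bis(triisopropylsilyl enol ether) F3.
- Under the conditions of step 6, F3 passes through the bis(dibromocyclopropane) F4 and rejoins the route at 10.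

**Step 6.**
- What may go wrong: base may eliminate aryloxide from the allylic ether, or tert-butoxide may desilylate the enol ether before carbene capture. The second carbene addition may stay incomplete. Tribromomethyl anion may attack enone that has already been released.
- Fallback: this sets out from 7 and comes back at 13. The one-carbon expansion is run with a bromine-free carbenoid under non-basic conditions, and all outer-ring bromine is brought in later.
- Simmons–Smith cyclopropanation in the Furukawa variant (Et2Zn, CH2I2, CH2Cl2, 0 °C) gives the bis(silyloxycyclopropane) F5.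
- FeCl3 in DMF opens the shared bond oxidatively (Ito–Saegusa ring expansion) to the bis(3-chloro ketone) F6.
- NaOAc in MeOH eliminates HCl to the bis(4-aryloxycyclohex-2-enone) F7.
- Br2 (6 equiv) in AcOH, as in step 7, aromatises F7 to the bis(4-hydroxyphenyl) ether F8. F8 takes up bromine at both ortho positions of each phenol and so arrives at 13.

**Step 7.**
- What may go wrong: acid may promote departure of the central aryloxy group. This can occur as non-oxidative aromatisation by elimination, or as enol-ether hydrolysis after double-bond migration. Either process competes with bromination at C3'.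
- Fallback: this sets out from 10 and comes back at 13. The dehydrogenation is done without acid and without bromine.
- Kinetic deprotonation with in-situ silylation (LiN(SiMe3)2, Me3SiCl, THF, −78 °C) gives the bis(cross-conjugated trimethylsilyl dienol ether) F9.
- DDQ with 2,6-lutidine in CH2Cl2 dehydrosilylates F9 to the dienone, which tautomerises to 12. Compound 12 is isolated in this variant.
- Br2 (2 equiv, CH2Cl2, 0 °C) then brominates ortho to each hydroxyl to give 13.

**Further compounds**
F1 | step 5 | 3-(triisopropylsilyloxy)cyclopent-2-en-1-one | CC(C)[Si](OC1=CC(=O)CC1)(C(C)C)C(C)C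
F2 | step 5 | 3-(triisopropylsilyloxy)cyclopent-2-en-1-ol (racemic) | CC(C)[Si](OC1=CC(O)CC1)(C(C)C)C(C)C
F3 | step 5 | 1,4-dibromo-2,5-dimethoxy-3,6-bis{[3-(triisopropylsilyloxy)cyclopent-2-en-1-yl]oxy}benzene (meso form drawn) | COc1c(Br)c(O[C@H]2CCC(O[Si](C(C)C)(C(C)C)C(C)C)=C2)c(OC)c(Br)c1O[C@@H]1CCC(O[Si](C(C)C)(C(C)C)C(C)C)=C1
F4 | step 5 | 1,4-dibromo-2,5-dimethoxy-3,6-bis{[6,6-dibromo-5-(triisopropylsilyloxy)bicyclo[3.1.0]hexan-2-yl]oxy}benzene (anti adduct, meso form drawn) | COc1c(Br)c(O[C@H]2CC[C@@]3(O[Si](C(C)C)(C(C)C)C(C)C)[C@@H]2C3(Br)Br)c(OC)c(Br)c1O[C@@H]1CC[C@]2(O[Si](C(C)C)(C(C)C)C(C)C)[C@H]1C2(Br)Br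
F5 | step 6 | 1,4-dibromo-2,5-dimethoxy-3,6-bis{[5-(triethylsilyloxy)bicyclo[3.1.0]hexan-2-yl]oxy}benzene (facial course not controlled, anti meso form drawn) | COc1c(Br)c(O[C@H]2CC[C@@]3(O[Si](CC)(CC)CC)[C@@H]2C3)c(OC)c(Br)c1O[C@@H]1CC[C@]2(O[Si](CC)(CC)CC)[C@H]1C2
F6 | step 6 | 4,4'-[(2,5-dibromo-3,6-dimethoxy-1,4-phenylene)bis(oxy)]bis(3-chlorocyclohexan-1-one) (diastereomer mixture) | COc1c(Br)c(OC2CCC(=O)CC2Cl)c(OC)c(Br)c1OC1CCC(=O)CC1Cl
F7 | step 6 | 4,4'-[(2,5-dibromo-3,6-dimethoxy-1,4-phenylene)bis(oxy)]bis(cyclohex-2-en-1-one) (meso form drawn) | COc1c(Br)c(O[C@H]2CCC(=O)C=C2)c(OC)c(Br)c1O[C@@H]1CCC(=O)C=C1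
F8 | step 6 | 4,4'-[(2,5-dibromo-3,6-dimethoxy-1,4-phenylene)bis(oxy)]diphenol | COc1c(Br)c(Oc2ccc(O)cc2)c(OC)c(Br)c1Oc1ccc(O)cc1
F9 | step 7 | 1,4-dibromo-2,5-dimethoxy-3,6-bis{[3-bromo-4-(trimethylsilyloxy)cyclohexa-2,4-dien-1-yl]oxy}benzene (meso form drawn) | COc1c(Br)c(O[C@H]2CC=C(O[Si](C)(C)C)C(Br)=C2)c(OC)c(Br)c1O[C@@H]1CC=C(O[Si](C)(C)C)C(Br)=C1
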